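**Plan**
Cuts, in retrosynthetic order: benzyl groups are placed on O7'' and O4'''. Then O1–C2 and O1''–C2'' are cut (cyclodehydration), then C2–C3 and C2''–C3'' (twofold Baker–Venkataraman transfer), then two aryl ester C–O bonds, and last the C3'–C8'' biaryl bond (Suzuki–Miyaura).
Enabling feature: in each pyranone, C2 is a former aroyl carbon and C3 a former acetyl methyl carbon. The central biaryl holds one of each. The carboxyl carbon on C1' of ring B becomes C2 of flavone 1 (the dimethoxy half). The acetyl group on C4a'' of ring A of flavone 2 (the dihydroxy half) supplies C4''/C3''. Each is joined to its partner through a phenolic oxygen, the future O1 or O1''.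
Forward order: ring A iodide, biaryl, ester on the future O1'', CHO to CO2H, ester on the future O1, both diketones in one operation, both pyranone rings closed together, debenzylation. All four benzene rings are bought.
Stereochemistry: the target has no stereocentre and no axial descriptor, so nothing has to be set.

Key step: step 7

Assumption: the C3'–C8'' axis has one ortho hydrogen (C2'–H) and no configuration is specified, so axial chirality is not controlled; 1,3-diketones are drawn as keto forms although they should be largely enolised.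

**Step 1**
Reactants: 1 2,4-dihydroxyacetophenone (resacetophenone)
Product: 2 1-(2,4-dihydroxy-3-iodophenyl)ethan-1-one
Conditions: I2 (0.4 equiv), HIO3 (0.2 equiv), EtOH–H2O, rt
Reagents that add atoms: iodine, II; iodic acid, OI(=O)=O
Why: Electrophilic aromatic iodination, known for resacetophenone to favour C3, the carbon ortho to both hydroxyl groups and so the most nucleophilic one, while HIO3 reoxidises iodide so that exactly one iodine equivalent is delivered and diiodination is held back.

**Step 2**
Reactants: 2 1-(2,4-dihydroxy-3-iodophenyl)ethan-1-one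
Product: 3 1-[4-(benzyloxy)-2-hydroxy-3-iodophenyl]ethan-1-one
Conditions: BnBr (1.05 equiv), K2CO3 (1.1 equiv), acetone, reflux
Reagents that add atoms: benzyl bromide, BrCc1ccccc1
Why: Williamson ether synthesis in which the 2-OH is held in a hydrogen bond to the acetyl carbonyl, so the free and more acidic 4-OH should be alkylated selectively by one equivalent of halide.

**Step 3**
Reactants: 3 1-[4-(benzyloxy)-2-hydroxy-3-iodophenyl]ethan-1-one; 4 (5-formyl-2-methoxyphenyl)boronic acid
Product: 5 3'-acetyl-6'-(benzyloxy)-2'-hydroxy-6-methoxy-[1,1'-biphenyl]-3-carbaldehyde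
Conditions: Pd(OAc)2 (5 mol %), SPhos (10 mol %), K3PO4 (3 equiv), 4 (1.5 equiv), 1,4-dioxane–H2O, 80 °C, Ar
Reagents that add atoms: none
Why: Suzuki–Miyaura coupling, in which the iodide adds readily to zerovalent palladium, the bulky electron-rich biarylphosphine SPhos is suited to tri-ortho-substituted biaryls, and phosphate is a mild enough base that Claisen–Schmidt condensation between acetyl and formyl groups should stay slow.

**Step 4**
Reactants: 5 3'-acetyl-6'-(benzyloxy)-2'-hydroxy-6-methoxy-[1,1'-biphenyl]-3-carbaldehyde; 6 4-(benzyloxy)benzoic acid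
Product: 8 6-acetyl-3-(benzyloxy)-2-(5-formyl-2-methoxyphenyl)phenyl 4-(benzyloxy)benzoate, via 4-(benzyloxy)benzoyl chloride 7 (not isolated)
Conditions: 6, (COCl)2, DMF (cat.), CH2Cl2, 0 °C to rt, evaporate; then 5, pyridine, DMAP (cat.), CH2Cl2, 0 °C to rt
Reagents that add atoms: oxalyl chloride, O=C(Cl)C(=O)Cl (its chlorine ends in 7 and is lost again on the way to 8)
Why: Acid chloride formation followed by DMAP-catalysed O-acylation, the standard entry to ortho-aroyloxyacetophenones, where the acylpyridinium ion should be reactive enough for the chelated, flanked phenol and the aldehyde is inert.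

**Step 5**
Reactants: 8 6-acetyl-3-(benzyloxy)-2-(5-formyl-2-methoxyphenyl)phenyl 4-(benzyloxy)benzoate
Product: 9 3-[3-acetyl-6-(benzyloxy)-2-{[4-(benzyloxy)benzoyl]oxy}phenyl]-4-methoxybenzoic acid
Conditions: NaClO2, NaH2PO4, 2-methyl-2-butene, THF–t-BuOH–H2O, 0 °C to rt
Reagents that add atoms: sodium chlorite, [Na+].[O-]Cl=O
Why: Pinnick oxidation takes the aryl aldehyde to the acid in a weakly acidic buffer that leaves the aryl ester, methyl ketone and benzyl ethers alone, and the alkene traps HOCl before it can chlorinate the alkoxyarenes.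

**Step 6**
Reactants: 9 3-[3-acetyl-6-(benzyloxy)-2-{[4-(benzyloxy)benzoyl]oxy}phenyl]-4-methoxybenzoic acid; 10 2-hydroxy-4-methoxyacetophenone (paeonol)
Product: 11 2-acetyl-5-methoxyphenyl 3-[3-acetyl-6-(benzyloxy)-2-{[4-(benzyloxy)benzoyl]oxy}phenyl]-4-methoxybenzoate
Conditions: EDC·HCl (N-(3-dimethylaminopropyl)-N'-ethylcarbodiimide hydrochloride, 1.3 equiv), DMAP (0.2 equiv), 10 (1.2 equiv), CH2Cl2, 0 °C to rt
Reagents that add atoms: none
Why: Steglich esterification, in which the carbodiimide activates the only free carboxyl group and DMAP relays the acyl group to the hydrogen-bonded phenol of 10, while the hindered, electron-rich aryl ester already present should not be attacked at room temperature.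

**Step 7**
Reactants: 11 2-acetyl-5-methoxyphenyl 3-[3-acetyl-6-(benzyloxy)-2-{[4-(benzyloxy)benzoyl]oxy}phenyl]-4-methoxybenzoate
Product: 12 1-[4-(benzyloxy)phenyl]-3-{4-(benzyloxy)-2-hydroxy-3-[5-(3-(2-hydroxy-4-methoxyphenyl)-3-oxopropanoyl)-2-methoxyphenyl]phenyl}propane-1,3-dione
Conditions: KOH (powdered, 6 equiv), dry pyridine, 50 °C; then ice-cold 1 M HCl
Reagents that add atoms: none
Why: Hydroxide deprotonates both aryl methyl ketones, and each enolate carbon adds to the carbonyl of the ester on the oxygen ortho to it, giving a transient six-membered cyclic alkoxide that breaks its C–O bond to leave a 1,3-diketone and a phenoxide; this is a twofold Baker–Venkataraman rearrangement, i.e. two intramolecular Claisen condensations in one molecule. The paeonol acetyl carbon bonds to the ring B carboxyl carbon (C3–C2), and the ring A acetyl carbon bonds to the 4-benzyloxybenzoyl carbon (C3''–C2''), so the biaryl acts as acyl donor on one side and as enolate on the other. The product contains no ring that was not already in 11 and no stereocentre is created, and the liberated phenoxides remain in place as the future O1 and O1''. The selectivity needed is the correct pairing of two enolates with two esters, and the ortho arrangement secures it. The matched pairs react through six-membered transition states, whereas the ring A enolate could reach the ring B ester only through a doubly meta-bridged nine-membered ring and the paeonol enolate could reach the ring A ester only through a thirteen-membered one. Deprotonation of each diketone by the excess base makes both transfers effectively irreversible, and dry powdered KOH in pyridine keeps saponification low.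

**Step 8**
Reactants: 12 the bis(1,3-diketone) of step 7
Product: 13 7-(benzyloxy)-2-[4-(benzyloxy)phenyl]-8-[2-methoxy-5-(7-methoxy-4-oxo-4H-chromen-2-yl)phenyl]-4H-chromen-4-one
Conditions: H2SO4 (cat.), AcOH, 80 °C
Reagents that add atoms: none
Why: Acid-catalysed cyclodehydration of ortho-hydroxyaryl 1,3-diketones, in which each phenolic oxygen adds 6-exo-trig to the aroyl-side carbonyl to give a cyclic hemiketal that loses water to the conjugated 4-pyranone, and only the hydroxyl ortho to each diketone can reach it, so O1–C2 and O1''–C2'' form unambiguously.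

**Step 9**
Reactants: 13 7-(benzyloxy)-2-[4-(benzyloxy)phenyl]-8-[2-methoxy-5-(7-methoxy-4-oxo-4H-chromen-2-yl)phenyl]-4H-chromen-4-one
Product: 14 7-hydroxy-2-(4-hydroxyphenyl)-8-[2-methoxy-5-(7-methoxy-4-oxo-4H-chromen-2-yl)phenyl]-4H-chromen-4-one (CNP0121664.0)
Conditions: BCl3 (6 equiv), pentamethylbenzene (6 equiv), CH2Cl2, −78 °C; then H2O
Reagents that add atoms: none
Why: Lewis-acid debenzylation with a non-Lewis-basic cation scavenger, in which benzylic C–O bonds ionise at −78 °C whereas the two aryl methyl ethers, neither of them peri to a carbonyl group, need far harsher treatment, and pentamethylbenzene takes up the benzyl cation before it can alkylate the phenols.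

**Compound list**
1 | 2,4-dihydroxyacetophenone | CC(=O)c1ccc(O)cc1O | starting material
2 | 1-(2,4-dihydroxy-3-iodophenyl)ethan-1-one | CC(=O)c1ccc(O)c(I)c1O | intermediate
3 | 1-[4-(benzyloxy)-2-hydroxy-3-iodophenyl]ethan-1-one | CC(=O)c1ccc(OCc2ccccc2)c(I)c1O | intermediate
4 | (5-formyl-2-methoxyphenyl)boronic acid | COc1ccc(C=O)cc1B(O)O | starting material
5 | 3'-acetyl-6'-(benzyloxy)-2'-hydroxy-6-methoxy-[1,1'-biphenyl]-3-carbaldehyde | CC(=O)c1ccc(OCc2ccccc2)c(-c2cc(C=O)ccc2OC)c1O | intermediate
6 | 4-(benzyloxy)benzoic acid | O=C(O)c1ccc(OCc2ccccc2)cc1 | starting material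
7 | 4-(benzyloxy)benzoyl chloride | O=C(Cl)c1ccc(OCc2ccccc2)cc1 | intermediate
8 | 6-acetyl-3-(benzyloxy)-2-(5-formyl-2-methoxyphenyl)phenyl 4-(benzyloxy)benzoate | CC(=O)c1ccc(OCc2ccccc2)c(-c2cc(C=O)ccc2OC)c1OC(=O)c1ccc(OCc2ccccc2)cc1 | intermediate
9 | 3-[3-acetyl-6-(benzyloxy)-2-{[4-(benzyloxy)benzoyl]oxy}phenyl]-4-methoxybenzoic acid | CC(=O)c1ccc(OCc2ccccc2)c(-c2cc(C(=O)O)ccc2OC)c1OC(=O)c1ccc(OCc2ccccc2)cc1 | intermediate
10 | 2-hydroxy-4-methoxyacetophenone (paeonol) | CC(=O)c1ccc(OC)cc1O | starting material
11 | biaryl diester with two ortho-acyloxyacetophenone units (name as in step 6) | CC(=O)c1ccc(OC)cc1OC(=O)c1ccc(OC)c(-c2c(OCc3ccccc3)ccc(C(C)=O)c2OC(=O)c2ccc(OCc3ccccc3)cc2)c1 | intermediate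
12 | biaryl bis(1,3-diketone) (name as in step 7) | COc1ccc(C(=O)CC(=O)c2ccc(OC)c(-c3c(OCc4ccccc4)ccc(C(=O)CC(=O)c4ccc(OCc5ccccc5)cc4)c3O)c2)c(O)c1 | intermediate
13 | 7''-O,4'''-O-dibenzyl biflavone (name as in step 8) | COc1ccc2c(=O)cc(-c3ccc(OC)c(-c4c(OCc5ccccc5)ccc5c(=O)cc(-c6ccc(OCc7ccccc7)cc6)oc45)c3)oc2c1 | intermediate
14 | 7-hydroxy-2-(4-hydroxyphenyl)-8-[2-methoxy-5-(7-methoxy-4-oxo-4H-chromen-2-yl)phenyl]-4H-chromen-4-one | COc1ccc2c(=O)cc(-c3ccc(OC)c(-c4c(O)ccc5c(=O)cc(-c6ccc(O)cc6)oc45)c3)oc2c1 | target

**Total step count:** 9. **Longest linear sequence:** 9 (1 to 14; compounds 4, 6 and 10 are bought and enter directly).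

**Steps most likely to fail**

*Step 3.*
- What may go wrong: the C–I bond sits between a benzyloxy group and a phenoxide. Slow transmetalation and reductive elimination could therefore let protodeboronation of 4, hydrodeiodination of 3, or base-induced aldol condensation between formyl and acetyl groups take over.
- Route of the fallback: it sets out from 3 and returns at 5. The phenol is first masked with chloromethyl methyl ether and i-Pr2NEt in CH2Cl2 to give 1-[4-(benzyloxy)-3-iodo-2-(methoxymethoxy)phenyl]ethan-1-one F1. This neutral iodide no longer forms an electron-rich, water-soluble phenoxide.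
- Coupling and return: F1 is coupled with 4 (Pd(OAc)2, SPhos, K3PO4, toluene with a little water) to give 3'-acetyl-6'-(benzyloxy)-6-methoxy-2'-(methoxymethoxy)-[1,1'-biphenyl]-3-carbaldehyde F2. Dilute aqueous HCl in THF then removes the acetal and gives 5.

*Step 7.*
- What may go wrong: saponification of the esters by hydroxide may compete with acyl transfer. The hindered ring A site may also lag behind the paeonol site, so the diketone formed first is exposed long enough for retro-Claisen cleavage.
- Route of the fallback: it sets out from 9 and returns at 13. It makes the same two C–C bonds one at a time, with a ring closure in between, so each transfer faces only one ester and can be tuned on its own.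
- First transfer and closure: acid 9, inert as its carboxylate, is rearranged with KOH in pyridine to 3-{6-(benzyloxy)-3-[3-(4-(benzyloxy)phenyl)-3-oxopropanoyl]-2-hydroxyphenyl}-4-methoxybenzoic acid F3. This is closed with catalytic H2SO4 in AcOH to 3-{7-(benzyloxy)-2-[4-(benzyloxy)phenyl]-4-oxo-4H-chromen-8-yl}-4-methoxybenzoic acid F4.
- Second transfer and closure: esterification of F4 with 10 (EDC·HCl, DMAP) gives 2-acetyl-5-methoxyphenyl 3-{7-(benzyloxy)-2-[4-(benzyloxy)phenyl]-4-oxo-4H-chromen-8-yl}-4-methoxybenzoate F5. A second, unhindered Baker–Venkataraman transfer gives 1-(2-hydroxy-4-methoxyphenyl)-3-(3-{7-(benzyloxy)-2-[4-(benzyloxy)phenyl]-4-oxo-4H-chromen-8-yl}-4-methoxyphenyl)propane-1,3-dione F6. Acid cyclodehydration of F6 then delivers 13.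

*Step 9.*
- What may go wrong: the flat biflavone may precipitate at −78 °C and both pyranone carbonyls bind BCl3, so cleavage of the flanked 7''-O-benzyl group may stall. Warming to force it invites loss of a methyl ether.
- Route of the fallback: it sets out from 12 and returns at 14 by reversing the order of the last two operations. The benzyl ethers are removed at the more soluble open-chain stage, where there is no C2=C3 double bond to over-reduce. Hydrogenolysis (H2, 1 atm, Pd/C, THF–EtOH, rt) gives 1-(4-hydroxyphenyl)-3-{2,4-dihydroxy-3-[5-(3-(2-hydroxy-4-methoxyphenyl)-3-oxopropanoyl)-2-methoxyphenyl]phenyl}propane-1,3-dione F7.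
- Return: catalytic H2SO4 in AcOH then closes both pyranones directly to 14. The additional free hydroxyl groups are para to their carbonyl groups and cannot cyclise.

**Further compounds**
F1 | step 3 | 1-[4-(benzyloxy)-3-iodo-2-(methoxymethoxy)phenyl]ethan-1-one | CC(=O)c1ccc(OCc2ccccc2)c(I)c1OCOC
F2 | step 3 | 3'-acetyl-6'-(benzyloxy)-6-methoxy-2'-(methoxymethoxy)-[1,1'-biphenyl]-3-carbaldehyde | CC(=O)c1ccc(OCc2ccccc2)c(-c2cc(C=O)ccc2OC)c1OCOC
F3 | step 7 | 3-{6-(benzyloxy)-3-[3-(4-(benzyloxy)phenyl)-3-oxopropanoyl]-2-hydroxyphenyl}-4-methoxybenzoic acid | O=C(O)c1ccc(OC)c(-c2c(OCc3ccccc3)ccc(C(=O)CC(=O)c3ccc(OCc4ccccc4)cc3)c2O)c1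
F4 | step 7 | 3-{7-(benzyloxy)-2-[4-(benzyloxy)phenyl]-4-oxo-4H-chromen-8-yl}-4-methoxybenzoic acid | O=C(O)c1ccc(OC)c(-c2c(OCc3ccccc3)ccc3c(=O)cc(-c4ccc(OCc5ccccc5)cc4)oc23)c1
F5 | step 7 | 2-acetyl-5-methoxyphenyl 3-{7-(benzyloxy)-2-[4-(benzyloxy)phenyl]-4-oxo-4H-chromen-8-yl}-4-methoxybenzoate | CC(=O)c1ccc(OC)cc1OC(=O)c1ccc(OC)c(-c2c(OCc3ccccc3)ccc3c(=O)cc(-c4ccc(OCc5ccccc5)cc4)oc23)c1
F6 | step 7 | 1-(2-hydroxy-4-methoxyphenyl)-3-(3-{7-(benzyloxy)-2-[4-(benzyloxy)phenyl]-4-oxo-4H-chromen-8-yl}-4-methoxyphenyl)propane-1,3-dione | COc1ccc(C(=O)CC(=O)c2ccc(OC)c(-c3c(OCc4ccccc4)ccc4c(=O)cc(-c5ccc(OCc6ccccc6)cc5)oc34)c2)c(O)c1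
F7 | step 9 | 1-(4-hydroxyphenyl)-3-{2,4-dihydroxy-3-[5-(3-(2-hydroxy-4-methoxyphenyl)-3-oxopropanoyl)-2-methoxyphenyl]phenyl}propane-1,3-dione | COc1ccc(C(=O)CC(=O)c2ccc(OC)c(-c3c(O)ccc(C(=O)CC(=O)c4ccc(O)cc4)c3O)c2)c(O)c1
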